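**Remark on the chemistry:** Bisoflavolin H has no stereocentre, no configured double bond and no hindered axis, so it is achiral and no enantiocontrol is needed. The only configured element in the route is the (E)-enaminone C=C, which is consumed in the key step.

## Retrosynthetic overview

1. The target is an 8-chloro-7-hydroxyisoflavone whose B ring is joined through its 4'-oxygen to C8 of genistein; the last operation is removal of four benzyl ethers.
2. Key disconnection: the C3–C1' bond of the chlorinated isoflavone together with the O1–C2 bond of the same pyranone ring, made in one photoredox radical arylation–annulation of an o-hydroxyaryl enaminone with an arenediazonium salt that carries the whole genistein unit.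
3. Enabling feature: in the chlorinated chromone C2 is an unsubstituted CH between O1 and C3, so O1–C2H=C3–C4=O is a masked push–pull enaminone ArC(=O)–CH=CH–NMe2 whose α-carbon (future C3) traps aryl radicals; C1' is para to the diaryl-ether oxygen, so the radical precursor is a stabilised 4-aryloxybenzenediazonium salt.
4. Diazonium fragment from genistein: per-benzylation, C8 iodination, borylation, oxidation to the C8 phenol, SNAr with 1-fluoro-4-nitrobenzene, nitro reduction, diazotisation. Enaminone from 2-chlororesorcinol: C-acetylation, 4-O-benzylation, amide-acetal condensation.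
5. Ring order: both rings of genistein arrive intact, the diaryl ether is made before the key step, and the pyranone ring of the chlorinated isoflavone is the only ring built, last, in the key step.

Key step: step 11

## Route

Step 1
Reactants: 1 genistein; 2 benzyl bromide
Product: 3 5,7-bis(benzyloxy)-3-[4-(benzyloxy)phenyl]-4H-chromen-4-one (tri-O-benzylgenistein)
Conditions: BnBr (4.5 equiv), K2CO3, cat. Bu4NI, DMF, 80 °C
Reagents that add atoms: benzyl bromide BrCc1ccccc1
Why: Williamson etherification in which excess halide, iodide catalysis and heat also cap the hydrogen-bonded 5-OH, which must be alkylated to steer step 2.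

Step 2
Reactants: 3 tri-O-benzylgenistein
Product: 4 5,7-bis(benzyloxy)-3-[4-(benzyloxy)phenyl]-8-iodo-4H-chromen-4-one
Conditions: NIS (1.1 equiv), TFA (0.3 equiv), MeCN/CH2Cl2, 0 °C to rt, dark
Reagents that add atoms: N-iodosuccinimide O=C1CCC(=O)N1I
Why: Electrophilic aromatic iodination of the phloroglucinol-type A ring, which for 5,7-dialkoxychromones (no free 5-OH to direct to C6) should occur at C8, the less encumbered activated position between the 7-alkoxy group and ring O1.

Step 3
Reactants: 4 8-iodo-tri-O-benzylgenistein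
Product: 5 5,7-bis(benzyloxy)-3-[4-(benzyloxy)phenyl]-8-(4,4,5,5-tetramethyl-1,3,2-dioxaborolan-2-yl)-4H-chromen-4-one
Conditions: B2pin2 (1.5 equiv), XPhos Pd G2 (3 mol%), KOAc, 1,4-dioxane, 90 °C
Reagents that add atoms: bis(pinacolato)diboron CC1(C)OB(OC1(C)C)B1OC(C)(C)C(C)(C)O1
Why: Miyaura borylation, with a bulky biarylphosphine palladacycle chosen because the C–I bond is flanked by two ortho oxygens.

Step 4
Reactants: 5 8-boronate
Product: 6 5,7-bis(benzyloxy)-3-[4-(benzyloxy)phenyl]-8-hydroxy-4H-chromen-4-one
Conditions: Oxone (1.1 equiv), acetone/H2O (unbuffered), 0 °C, 15 min; aq. NaHSO3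
Reagents that add atoms: potassium peroxymonosulfate (active component of Oxone) [K+].[O-]S(=O)(=O)OO
Why: Oxidative ipso-hydroxylation of the aryl boronate (1,2-aryl shift from boron to oxygen), kept short and unbuffered so that the chromone C2=C3 bond is not epoxidised.

Step 5
Reactants: 6 8-hydroxy-tri-O-benzylgenistein; 7 1-fluoro-4-nitrobenzene
Product: 8 5,7-bis(benzyloxy)-3-[4-(benzyloxy)phenyl]-8-(4-nitrophenoxy)-4H-chromen-4-one
Conditions: 7 (1.3 equiv), K2CO3, DMF, 80 °C
Reagents that add atoms: 1-fluoro-4-nitrobenzene O=[N+]([O-])c1ccc(F)cc1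
Why: SNAr (addition–elimination through a Meisenheimer complex) of the C8 phenoxide on the para-nitro-activated fluoride, a reaction that tolerates di-ortho-oxygenated phenoxides, under anhydrous carbonate that does not open the pyranone.

Step 6
Reactants: 8 nitro diaryl ether
Product: 9 8-(4-aminophenoxy)-5,7-bis(benzyloxy)-3-[4-(benzyloxy)phenyl]-4H-chromen-4-one
Conditions: Fe powder (6 equiv), AcOH, EtOH/THF, 60 °C
Reagents that add atoms: none
Why: Béchamp-type dissolving-metal reduction of the nitro group, which unlike catalytic hydrogenation leaves the benzyl ethers and the chromone double bond intact.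

Step 7
Reactants: 9 aniline
Product: 10 4-({5,7-bis(benzyloxy)-3-[4-(benzyloxy)phenyl]-4-oxo-4H-chromen-8-yl}oxy)benzenediazonium tetrafluoroborate
Conditions: t-BuONO (1.3 equiv), HBF4·OEt2 (1.5 equiv), THF/MeCN, −15 to 0 °C; precipitation with Et2O
Reagents that add atoms: tert-butyl nitrite CC(C)(C)ON=O; tetrafluoroboric acid (diethyl ether complex) [H+].F[B-](F)(F)F
Why: Anhydrous diazotisation with an alkyl nitrite, giving an arenediazonium tetrafluoroborate that the para-aryloxy donor stabilises enough for it to be precipitated and used directly.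

Step 8
Reactants: 11 2-chlororesorcinol; 12 acetic acid
Product: 13 1-(3-chloro-2,4-dihydroxyphenyl)ethan-1-one
Conditions: AcOH, BF3·OEt2 (3 equiv), 90 °C; then aq. NaOAc
Reagents that add atoms: acetic acid CC(=O)O
Why: Nencki-type Friedel–Crafts C-acylation at C4 (C4 and C6 are equivalent, each ortho to one OH and para to the other), stopping at mono-acylation because the chelated ketone is deactivated.

Step 9
Reactants: 13 3-chloro-2,4-dihydroxyacetophenone; 2 benzyl bromide
Product: 14 1-[4-(benzyloxy)-3-chloro-2-hydroxyphenyl]ethan-1-one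
Conditions: BnBr (1.05 equiv), K2CO3 (1.2 equiv), acetone, 56 °C
Reagents that add atoms: benzyl bromide BrCc1ccccc1
Why: Williamson etherification selective for the free, more acidic 4-OH, the 2-OH being held in a hydrogen bond to the ketone.

Step 10
Reactants: 14 4-O-benzyl ketone; 15 N,N-dimethylformamide dimethyl acetal
Product: 16 (E)-1-[4-(benzyloxy)-3-chloro-2-hydroxyphenyl]-3-(dimethylamino)prop-2-en-1-one
Conditions: DMF-DMA (2 equiv), toluene, 100 °C
Reagents that add atoms: N,N-dimethylformamide dimethyl acetal COC(OC)N(C)C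
Why: Condensation of the methyl ketone with the amide acetal (enaminone formation) gives the (E)-β-(dimethylamino)enone, the chelated 2-OH staying free as the annulation requires.

Step 11
Reactants: 10 diazonium tetrafluoroborate; 16 enaminone
Product: 18 tetra-O-benzyl bisoflavolin H, via 2-(dimethylamino)isoflavanone 17 (not isolated)
Conditions: 16 (1.5 equiv), eosin Y (2 mol%), DMSO/MeCN, green LEDs (530 nm), 20 °C, N2
Reagents that add atoms: none
Why: Photoexcited eosin Y transfers one electron to 10, which loses N2 to give the aryl σ-radical; this adds to the α-carbon of the push–pull enaminone 16 (the future C3) to give an α-amino radical, which is oxidised to an iminium ion by the eosin Y radical cation or, in a chain, by a further diazonium ion. The ortho phenol traps the iminium ion to give the 2-(dimethylamino)isoflavanone 17, and loss of dimethylamine, which ends as its HBF4 salt and so buffers the medium, delivers the chromone. The closest known reaction type is the visible-light photoredox Meerwein-type arylation–annulation of o-hydroxyaryl enaminones with arenediazonium salts to give isoflavones, applied here to a diazonium salt that carries a complete protected isoflavone. The one ring that closes, the pyranone of the chlorinated isoflavone, closes by 6-exo-trig attack of the phenol oxygen on the iminium carbon (the C=N+ bond lies outside the new ring), followed by β-elimination of the amine. No stereocentre is created in the product, since the two sp3 carbons of 17 form without control and are both flattened again in the elimination. The step needs C–C bond formation at the α- and not the β-carbon, secured by the polarisation of the enaminone (largest HOMO coefficient at Cα, nitrogen-stabilised radical after addition), and it needs the radical path to outrun polar azo coupling at the same carbon, secured by the weakly electrophilic yet easily reduced para-aryloxy diazonium ion and the excess of 16.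

Step 12
Reactants: 18 tetra-O-benzyl bisoflavolin H
Product: 19 bisoflavolin H
Conditions: BCl3 (12 equiv), pentamethylbenzene (12 equiv), CH2Cl2, −78 to −20 °C; MeOH quench
Reagents that add atoms: none
Why: Lewis-acid O-debenzylation with BCl3, in which pentamethylbenzene traps the benzyl cations by Friedel–Crafts alkylation so that the electron-rich A ring is not C-benzylated, while the aryl chloride, the diaryl ether and both chromones are inert.

## Compound list

1 | genistein, 5,7-dihydroxy-3-(4-hydroxyphenyl)-4H-chromen-4-one | O=c1c(-c2ccc(O)cc2)coc2cc(O)cc(O)c12 | starting material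
2 | benzyl bromide | BrCc1ccccc1 | starting material
3 | 5,7-bis(benzyloxy)-3-[4-(benzyloxy)phenyl]-4H-chromen-4-one | O=c1c(-c2ccc(OCc3ccccc3)cc2)coc2cc(OCc3ccccc3)cc(OCc3ccccc3)c12 | intermediate
4 | 5,7-bis(benzyloxy)-3-[4-(benzyloxy)phenyl]-8-iodo-4H-chromen-4-one | O=c1c(-c2ccc(OCc3ccccc3)cc2)coc2c(I)c(OCc3ccccc3)cc(OCc3ccccc3)c12 | intermediate
5 | 5,7-bis(benzyloxy)-3-[4-(benzyloxy)phenyl]-8-(4,4,5,5-tetramethyl-1,3,2-dioxaborolan-2-yl)-4H-chromen-4-one | O=c1c(-c2ccc(OCc3ccccc3)cc2)coc2c(B3OC(C)(C)C(C)(C)O3)c(OCc3ccccc3)cc(OCc3ccccc3)c12 | intermediate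
6 | 5,7-bis(benzyloxy)-3-[4-(benzyloxy)phenyl]-8-hydroxy-4H-chromen-4-one | O=c1c(-c2ccc(OCc3ccccc3)cc2)coc2c(O)c(OCc3ccccc3)cc(OCc3ccccc3)c12 | intermediate
7 | 1-fluoro-4-nitrobenzene | O=[N+]([O-])c1ccc(F)cc1 | starting material
8 | 5,7-bis(benzyloxy)-3-[4-(benzyloxy)phenyl]-8-(4-nitrophenoxy)-4H-chromen-4-one | O=c1c(-c2ccc(OCc3ccccc3)cc2)coc2c(Oc3ccc([N+](=O)[O-])cc3)c(OCc3ccccc3)cc(OCc3ccccc3)c12 | intermediate
9 | 8-(4-aminophenoxy)-5,7-bis(benzyloxy)-3-[4-(benzyloxy)phenyl]-4H-chromen-4-one | O=c1c(-c2ccc(OCc3ccccc3)cc2)coc2c(Oc3ccc(N)cc3)c(OCc3ccccc3)cc(OCc3ccccc3)c12 | intermediate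
10 | 4-({5,7-bis(benzyloxy)-3-[4-(benzyloxy)phenyl]-4-oxo-4H-chromen-8-yl}oxy)benzenediazonium tetrafluoroborate | O=c1c(-c2ccc(OCc3ccccc3)cc2)coc2c(Oc3ccc([N+]#N)cc3)c(OCc3ccccc3)cc(OCc3ccccc3)c12.F[B-](F)(F)F | intermediate
11 | 2-chlororesorcinol, 2-chlorobenzene-1,3-diol | Oc1cccc(O)c1Cl | starting material
12 | acetic acid | CC(=O)O | starting material
13 | 1-(3-chloro-2,4-dihydroxyphenyl)ethan-1-one | CC(=O)c1ccc(O)c(Cl)c1O | intermediate
14 | 1-[4-(benzyloxy)-3-chloro-2-hydroxyphenyl]ethan-1-one | CC(=O)c1ccc(OCc2ccccc2)c(Cl)c1O | intermediate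
15 | N,N-dimethylformamide dimethyl acetal | COC(OC)N(C)C | starting material
16 | (E)-1-[4-(benzyloxy)-3-chloro-2-hydroxyphenyl]-3-(dimethylamino)prop-2-en-1-one | CN(C)/C=C/C(=O)c1ccc(OCc2ccccc2)c(Cl)c1O | intermediate
17 | 7-(benzyloxy)-8-chloro-2-(dimethylamino)-3-[4-({5,7-bis(benzyloxy)-3-[4-(benzyloxy)phenyl]-4-oxo-4H-chromen-8-yl}oxy)phenyl]chroman-4-one (transient; C2 and C3 form without control and are both lost in the same flask) | CN(C)C1Oc2c(Cl)c(OCc3ccccc3)ccc2C(=O)C1c1ccc(Oc2c(OCc3ccccc3)cc(OCc3ccccc3)c3c(=O)c(-c4ccc(OCc5ccccc5)cc4)coc23)cc1 | intermediate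
18 | tetra-O-benzyl bisoflavolin H, 7-(benzyloxy)-3-[4-({5,7-bis(benzyloxy)-3-[4-(benzyloxy)phenyl]-4-oxo-4H-chromen-8-yl}oxy)phenyl]-8-chloro-4H-chromen-4-one | O=c1c(-c2ccc(Oc3c(OCc4ccccc4)cc(OCc4ccccc4)c4c(=O)c(-c5ccc(OCc6ccccc6)cc5)coc34)cc2)coc2c(Cl)c(OCc3ccccc3)ccc12 | intermediate
19 | bisoflavolin H | O=c1c(-c2ccc(Oc3c(O)cc(O)c4c(=O)c(-c5ccc(O)cc5)coc34)cc2)coc2c(Cl)c(O)ccc12 | target

## Summary

Total step count: 12. Longest linear sequence: 9 steps (steps 1–7, 11 and 12); the enaminone branch (steps 8–10) joins at step 11.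

Steps most likely to fail:

1. **Step 11 (key step).** Polar azo coupling of the diazonium ion at the enaminone α-carbon, hydrogen abstraction by the aryl radical (hydrodediazoniation) and acid-triggered closure of 16 to the 3-unsubstituted chromone can each consume a partner without forming the C3–C1' bond. The fallback replaces the radical union by a two-electron cross-coupling and sets out from 16 and 9. Iodine-mediated cyclisation of 16 (I2, CHCl3, rt) should give 7-(benzyloxy)-8-chloro-3-iodo-4H-chromen-4-one F1. Sandmeyer-type borylation of 9 (t-BuONO, B2pin2, MeCN, rt) should give 5,7-bis(benzyloxy)-3-[4-(benzyloxy)phenyl]-8-[4-(4,4,5,5-tetramethyl-1,3,2-dioxaborolan-2-yl)phenoxy]-4H-chromen-4-one F2. Suzuki–Miyaura coupling of F1 and F2 (PdCl2(dppf), K3PO4, dioxane/H2O, 80 °C) comes back to the route at 18.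

2. **Step 2.** Iodination may divide between C8 and C6 or run on to the 6,8-diiodide, and a C6 isomer would carry through unnoticed to a 6-aryloxy product. The fallback fixes the position through the free 5-OH and sets out from 1. Selective benzylation of the two non-chelated phenols (BnBr 2.2 equiv, K2CO3, acetone, 56 °C) gives 7-(benzyloxy)-3-[4-(benzyloxy)phenyl]-5-hydroxy-4H-chromen-4-one F3. Elbs persulfate oxidation (K2S2O8, aq. KOH/pyridine, rt), which can only occur para to the 5-OH, gives potassium 7-(benzyloxy)-3-[4-(benzyloxy)phenyl]-5-hydroxy-4-oxo-4H-chromen-8-yl sulfate F4, hydrolysed without isolation (dilute HCl, Na2SO3, 70 °C) to 7-(benzyloxy)-3-[4-(benzyloxy)phenyl]-5,8-dihydroxy-4H-chromen-4-one F5. SNAr with 7 at the non-chelated 8-OH (K2CO3 1 equiv, DMF, 60 °C) gives 7-(benzyloxy)-3-[4-(benzyloxy)phenyl]-5-hydroxy-8-(4-nitrophenoxy)-4H-chromen-4-one F6. Benzylation of the 5-OH (BnBr, K2CO3, DMF, 80 °C) comes back to the route at 8, so steps 3–5 are bypassed as well.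

3. **Step 3.** At the doubly ortho-oxygenated C–I bond, transmetalation may be slow enough for reductive loss of iodine to take over. The fallback forms the diaryl ether directly at the iodide carbon and sets out from 4: copper-catalysed Ullmann O-arylation of 4-aminophenol (CuI, picolinic acid, K3PO4, DMSO, 90 °C), a coupling known to favour the phenol oxygen over the aniline nitrogen, should give 9 directly. It comes back to the route at 9, bypasses 5, 6 and 8, and needs no new compound (entry F0).

Further compounds
F1 | step 11 | 7-(benzyloxy)-8-chloro-3-iodo-4H-chromen-4-one | O=c1c(I)coc2c(Cl)c(OCc3ccccc3)ccc12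
F2 | step 11 | 5,7-bis(benzyloxy)-3-[4-(benzyloxy)phenyl]-8-[4-(4,4,5,5-tetramethyl-1,3,2-dioxaborolan-2-yl)phenoxy]-4H-chromen-4-one | O=c1c(-c2ccc(OCc3ccccc3)cc2)coc2c(Oc3ccc(B4OC(C)(C)C(C)(C)O4)cc3)c(OCc3ccccc3)cc(OCc3ccccc3)c12
F3 | step 2 | 7-(benzyloxy)-3-[4-(benzyloxy)phenyl]-5-hydroxy-4H-chromen-4-one | O=c1c(-c2ccc(OCc3ccccc3)cc2)coc2cc(OCc3ccccc3)cc(O)c12
F4 | step 2 | potassium 7-(benzyloxy)-3-[4-(benzyloxy)phenyl]-5-hydroxy-4-oxo-4H-chromen-8-yl sulfate | O=c1c(-c2ccc(OCc3ccccc3)cc2)coc2c(OS(=O)(=O)[O-])c(OCc3ccccc3)cc(O)c12.[K+]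
F5 | step 2 | 7-(benzyloxy)-3-[4-(benzyloxy)phenyl]-5,8-dihydroxy-4H-chromen-4-one | O=c1c(-c2ccc(OCc3ccccc3)cc2)coc2c(O)c(OCc3ccccc3)cc(O)c12
F6 | step 2 | 7-(benzyloxy)-3-[4-(benzyloxy)phenyl]-5-hydroxy-8-(4-nitrophenoxy)-4H-chromen-4-one | O=c1c(-c2ccc(OCc3ccccc3)cc2)coc2c(Oc3ccc([N+](=O)[O-])cc3)c(OCc3ccccc3)cc(O)c12
F0 | step 3 | none | none
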